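Slowness of the wanted step is not the trouble in south-west, where electrophile's half-life by step 4 alone, with the other concentrations as charged, is 6.2 min, short against the 30 min; but just after the start that step, electrophile + nucleophile, uses nucleophile at 0.62 of the rate at which self-condensation uses it.

    2 nucleophile → self-condensation product (k1 = 0.00100 /M/s)
    gas ⇌ free base, rate k2*(csat - [free base]) (k2 = 0.0141 /s, csat = 200 mM)
    acid set free + target → side product (k3 = 0.00146 /M/s)
    electrophile + nucleophile → acid set free + target (k4 = 0.00124 /M/s)
    acid set free + free base ⇌ salt of the base, settled at all times (K5 = 35800 /M)
    nucleophile + acid set free ⇌ protonated nucleophile, settled at all times (K6 = 35.7 /M)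

all flasks: electrophile 1.5 M; gas 200 mM (held); time 30 min
- north-east: nucleophile 3.00 M
- south-west: nucleophile 1.50 M

- part of the electrophile that has reacted at the end, north-east
- part of the electrophile that has reacted at the end, south-west
- what raising the concentration of nucleophile from its lowest to its highest value here does to the part of the electrophile that has reacted (changes below 5 percentage points count as none) (no change / it rises / it falls)

- a doubled species enters its step squared and goes two at a time
- at the start none of free base is dissolved
- run time (north-east): 30 min

Take the main step by itself first. In south-west the equal charges decay by second order, and 30 min brings 77.0 % of the electrophile to reaction. North-east, with twice the nucleophile, reaches 98.2 %.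

Now add self-condensation. Let σ = 0.620, the selectivity factor, the rate constant of the wanted step over twice that of self-condensation. Each electrophile that reacts then costs one nucleophile plus [nucleophile]/(σ[electrophile]) more, a relation with no time in it. Integrated down to zero nucleophile, it leaves the unreacted fraction (1 + mb)^(−1/m), where b is the equivalents of nucleophile charged and m is 1/σ less 1, here 0.613. The ceiling on the part reacted drops to 54.2 % in south-west and 72.9 % in north-east.

The approach comes next. With electrophile held at its ceiling value, nucleophile's rate law integrates in closed form, leaving 0.0860 M in south-west and 0.149 M in north-east at 30 min. Counting that remainder as electrophile still to react, my figures are 48.4 % and 62.9 %, on the low side because the held electrophile understates the wanted step.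

The rest changes little. Step 3 consumes target, not electrophile . Free base at saturation binds acid 66.9 times as strongly as north-east's starting nucleophile does. Acid first appears in north-east at twice the gas's top supply of 0.169 M/min, but the transfer time of the gas, 1.18 min, is less than the 4.48 min lifetime of electrophile at north-east's starting nucleophile.

The forecast says 68 % (63 % to 73 %) for north-east and 52 % (47 % to 57 %) for south-west, both above my figures , and it rises: “the higher starting charge gains a clear but less than proportional advantage”. The simulation gives 67.1 % and 50.2 %, so the part reacted responds as follows: it rises, by 17 percentage points. After 300 min the two stand at 73.4 % and 54.2 %.

Raise south-west's electrophile to 2.5 M and nucleophile, at 0.600 equiv, becomes the limiting reagent. The same σ gives a ceiling of 40.0 %, lower than south-west's. The same integration leaves 0.0206 M of nucleophile at 30 min, hence 39.2 % reacted. That flask ends with 39.7 % of its electrophile reacted and 1.09 % of its nucleophile left.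

Its constants are invented; what happens was integrated by code.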